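**Retrosynthetic overview**
1. The target (7'-hydroxylariciresinol) comes from the bis-allyl ether by Pd-catalysed deallylation. The C7' carbinol comes from ketoreductase reduction of a 4-aroyl-THF ketone.
2. The THF ring is closed last, by 5-exo-tet etherification of the C7 alkoxide onto a primary tosylate. The 1,4-diol comes from selective lactone reduction.
3. The C8'–C7' bond comes from an aldol of a trans-paraconate lactone enolate with an aryl aldehyde. The lactone (the first ring formed) comes from Ru-catalysed asymmetric transfer hydrogenation with DKR of a 2-aroylsuccinate, which sets C7 and C8. The THF is the second ring formed.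
4. The aroylsuccinate is built from methyl vanillate, tBuOAc and methyl bromoacetate. Phenols are carried as allyl ethers.

Assumption: the (S,S)-Ru-TsDPEN ATH–DKR gives the 2,3-syn (7S,8S) hydroxy diester, which lactonises to the trans-lactone. The C7' epimer mixture from the aldol is carried forward and erased by oxidation in Step 14. The aldol adds anti to the adjacent C3 ester (3,4-trans).

---

**Step 1**
Reactants: 1 methyl vanillate; 2 allyl bromide
Product: 3 methyl 4-(allyloxy)-3-methoxybenzoate
Conditions: K2CO3, DMF, 60 °C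
Reagents that add atoms: allyl bromide (2), C=CCBr
Why: Williamson O-allylation of the phenol; the allyl ether survives the later strong bases and hydrides and is removed under neutral Pd(0) conditions.

**Step 2**
Reactants: 4 vanillin; 2 allyl bromide
Product: 5 4-(allyloxy)-3-methoxybenzaldehyde
Conditions: K2CO3, DMF, 60 °C
Reagents that add atoms: allyl bromide (2), C=CCBr
Why: Same Williamson allylation, giving the aldehyde partner for Step 7.

**Step 3**
Reactants: 3 methyl 4-(allyloxy)-3-methoxybenzoate; 6 tert-butyl acetate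
Product: 7 tert-butyl 3-[4-(allyloxy)-3-methoxyphenyl]-3-oxopropanoate
Conditions: tBuOAc (2.5 equiv) + LDA (2.5 equiv), THF, –78 → 0 °C
Reagents that add atoms: tert-butyl acetate (6), CC(=O)OC(C)(C)C
Why: Crossed Claisen condensation of the lithium tert-butyl acetate enolate with the aryl ester. The second equivalent deprotonates the β-ketoester and drives the reaction. The tBu ester is chosen so that it survives LiBH4 later.

**Step 4**
Reactants: 7 β-ketoester; 8 methyl bromoacetate
Product: 9 1-tert-butyl 4-methyl 2-[4-(allyloxy)-3-methoxybenzoyl]succinate (racemic at C2)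
Conditions: K2CO3, acetone, 50 °C
Reagents that add atoms: methyl bromoacetate (8), COC(=O)CBr
Why: C-Alkylation of the stabilised β-ketoester enolate (monoalkylation) installs the C8–C8' unit and the C9' ester. The racemic α-centre is epimerisable, which is what the DKR in Step 5 needs.

**Step 5**
Reactants: 9 aroylsuccinate
Product: 10 1-tert-butyl 4-methyl (2S)-2-[(S)-[4-(allyloxy)-3-methoxyphenyl](hydroxy)methyl]succinate (syn)
Conditions: RuCl[(S,S)-TsDPEN](p-cymene) (1 mol %), HCO2H/Et3N 5:2, EtOAc, 35 °C
Reagents that add atoms: none (formic acid is only the hydride source)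
Why: Noyori–Ikariya asymmetric transfer hydrogenation with dynamic kinetic resolution. The (S,S)-catalyst sets C7 as S. Fast racemisation of the α-carbon (C8) lets the catalyst funnel it to the syn diastereomer. This is the first stereocentre and it is set by asymmetric catalysis.

**Step 6**
Reactants: 10 hydroxy diester
Product: 11 tert-butyl (2S,3S)-2-[4-(allyloxy)-3-methoxyphenyl]-5-oxotetrahydrofuran-3-carboxylate (trans paraconate lactone)
Conditions: PPTS (20 mol %), toluene, 70 °C, 4 Å MS
Reagents that add atoms: none (MeOH is lost)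
Why: Acid-catalysed γ-lactonisation of the C7–OH onto the unhindered methyl ester (C9'). The tBu ester cannot close (it would give a β-lactone). The syn relationship gives the trans ring, and no stereocentre is touched.

**Step 7**
Reactants: 11 lactone; 5 aldehyde
Product: 12 tert-butyl (2S,3S,4R)-4-{[4-(allyloxy)-3-methoxyphenyl](hydroxy)methyl}-2-[4-(allyloxy)-3-methoxyphenyl]-5-oxotetrahydrofuran-3-carboxylate (C7' epimer mixture)
Conditions: LiHMDS (1.05 equiv), THF, –78 °C; then 5, –78 °C; quench NH4Cl at –78 °C
Reagents that add atoms: aldehyde 5 (already numbered)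
Why: Lithium enolate aldol. The lactone α-H is far more acidic than the tBu ester α-H, so only the lactone enolises. The aldehyde approaches anti to the adjacent C3 ester, setting C8' (3,4-trans). C7' is formed as an epimer mixture. Trans-fused bis-lactonisation of the alkoxide is geometrically impossible.

**Step 8**
Reactants: 12 aldol adduct
Product: 13 the C7'-O-TBS ether (C7' epimer mixture)
Conditions: TBSOTf (1.5 equiv), 2,6-lutidine, CH2Cl2, –78 → –20 °C
Reagents that add atoms: TBSOTf, CC(C)(C)[Si](C)(C)OS(=O)(=O)C(F)(F)F
Why: Silylation of the only free OH masks it for the reductions and base step that follow. Low temperature protects the tBu ester from silyl triflate cleavage.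

**Step 9**
Reactants: 13 silyl ether
Product: 14 tert-butyl (2S,3S)-3-[4-(allyloxy)-3-methoxyphenyl]-2-{(2S)-1-[4-(allyloxy)-3-methoxyphenyl]-1-(TBSO)-3-hydroxypropan-2-yl}-3-hydroxypropanoate (C1' epimer mixture)
Conditions: LiBH4 (3 equiv), THF, MeOH (cat.), 0 °C → rt
Reagents that add atoms: none
Why: The γ-lactone is the most electrophilic carbonyl, so LiBH4 reduces it to the primary alcohol (C9') and frees the C7–OH. The hindered tBu ester and the TBS ether are untouched. No stereocentre is affected.

**Step 10**
Reactants: 14 diol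
Product: 15 the C9'-O-tosylate (C7–OH free, C1' epimer mixture)
Conditions: TsCl (1.1 equiv), pyridine, CH2Cl2, 0 °C
Reagents that add atoms: TsCl, Cc1ccc(cc1)S(=O)(=O)Cl
Why: Selective sulfonylation of the unhindered primary alcohol over the secondary benzylic C7–OH.

**Step 11**
Reactants: 15 tosylate
Product: 16 tert-butyl (2S,3S,4S)-2-aryl-4-[aryl(TBSO)methyl]tetrahydrofuran-3-carboxylate (C7' epimer mixture; aryl = 4-allyloxy-3-methoxyphenyl)
Conditions: NaH (1.5 equiv), THF, 0 °C → rt
Reagents that add atoms: none (TsONa is lost)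
Why: Intramolecular Williamson etherification (5-exo-tet) by the C7 alkoxide onto the primary tosylate. The C7–O bond is never broken, so C7 is retained. The THF ring is formed here.

**Step 12**
Reactants: 16 THF ester
Product: 17 {(2S,3R,4S)-2-aryl-4-[aryl(TBSO)methyl]tetrahydrofuran-3-yl}methanol
Conditions: LiAlH4 (2 equiv), THF, 0 → 40 °C
Reagents that add atoms: none
Why: Ester reduction to the C9 primary alcohol. The ether, allyl ethers and TBS group are stable to LiAlH4. C8 is now no longer epimerisable.

**Step 13**
Reactants: 17 TBS ether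
Product: 18 the THF diol (C9-OH and free C7'-OH; C7' epimer mixture)
Conditions: HF·pyridine, pyridine/THF, 0 °C → rt
Reagents that add atoms: none (the TBS group leaves as TBSF)
Why: Fluoride desilylation exposes the C7' benzylic alcohol for oxidation. Buffering with pyridine protects the acid-sensitive benzylic THF ether.

**Step 14**
Reactants: 18 diol
Product: 19 {(2S,3R,4S)-4-[4-(allyloxy)-3-methoxybenzoyl]-2-[4-(allyloxy)-3-methoxyphenyl]tetrahydrofuran-3-yl}methanol
Conditions: activated MnO2 (20 equiv), CH2Cl2, rt
Reagents that add atoms: none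
Why: MnO2 oxidises only the electron-rich secondary benzylic alcohol and leaves the unactivated primary alcohol alone. Both C7' epimers converge to one ketone. Neutral conditions keep C8' (3,4-trans) intact and avoid β-alkoxy-ketone elimination.

**Step 15**
Reactants: 19 ketone
Product: 20 {(2S,3R,4S)-2-aryl-4-[(S)-aryl(hydroxy)methyl]tetrahydrofuran-3-yl}methanol (bis-allyl ether)
Conditions: ketoreductase (KRED, oxidoreductase class; panel member selected for the (S)-benzylic alcohol), NADP+ (cat.), glucose/GDH, KPi pH 7.0, 10% DMSO, 30 °C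
Reagents that add atoms: none
Why: Enzymatic ketone reduction. The enzyme active site dictates the hydride face, setting C7' as S with high de, and the free primary OH does not interfere.

**Step 16**
Reactants: 20 bis-allyl ether
Product: 21 target, {(2S,3R,4S)-2-(4-hydroxy-3-methoxyphenyl)-4-[(S)-hydroxy(4-hydroxy-3-methoxyphenyl)methyl]oxolan-3-yl}methanol
Conditions: Pd(PPh3)4 (5 mol %), K2CO3, MeOH, rt
Reagents that add atoms: none (the allyl groups go to MeOH as allyl methyl ether)
Why: Tsuji–Trost deallylation of the aryl allyl ethers under neutral conditions. Hydrogenolysis is avoided, so the benzylic C–O bonds and all four stereocentres are untouched.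

---

**Compound list**

1 | methyl vanillate (methyl 4-hydroxy-3-methoxybenzoate) | COC(=O)c1ccc(O)c(OC)c1 | starting material
2 | allyl bromide | C=CCBr | starting material
3 | methyl 4-(allyloxy)-3-methoxybenzoate | COC(=O)c1ccc(OCC=C)c(OC)c1 | intermediate
4 | vanillin | COc1cc(C=O)ccc1O | starting material
5 | 4-(allyloxy)-3-methoxybenzaldehyde | O=Cc1ccc(OCC=C)c(OC)c1 | intermediate
6 | tert-butyl acetate | CC(=O)OC(C)(C)C | starting material
7 | tert-butyl 3-aryl-3-oxopropanoate | CC(C)(C)OC(=O)CC(=O)c1ccc(OCC=C)c(OC)c1 | intermediate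
8 | methyl bromoacetate | COC(=O)CBr | starting material
9 | 1-tert-butyl 4-methyl 2-aroylsuccinate | COC(=O)CC(C(=O)OC(C)(C)C)C(=O)c1ccc(OCC=C)c(OC)c1 | intermediate
10 | syn hydroxy diester (7S,8S) | COC(=O)C[C@H](C(=O)OC(C)(C)C)[C@H](O)c1ccc(OCC=C)c(OC)c1 | intermediate
11 | trans paraconate lactone (2S,3S) | CC(C)(C)OC(=O)[C@H]1CC(=O)O[C@@H]1c2ccc(OCC=C)c(OC)c2 | intermediate
12 | aldol adduct (C7' mixture) | CC(C)(C)OC(=O)[C@H]1[C@H](C(O)c2ccc(OCC=C)c(OC)c2)C(=O)O[C@@H]1c3ccc(OCC=C)c(OC)c3 | intermediate
13 | C7'-OTBS lactone | CC(C)(C)OC(=O)[C@H]1[C@H](C(O[Si](C)(C)C(C)(C)C)c2ccc(OCC=C)c(OC)c2)C(=O)O[C@@H]1c3ccc(OCC=C)c(OC)c3 | intermediate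
14 | open-chain diol tBu ester | CC(C)(C)OC(=O)[C@H]([C@H](O)c1ccc(OCC=C)c(OC)c1)[C@@H](CO)C(O[Si](C)(C)C(C)(C)C)c1ccc(OCC=C)c(OC)c1 | intermediate
15 | primary tosylate | CC(C)(C)OC(=O)[C@H]([C@H](O)c1ccc(OCC=C)c(OC)c1)[C@@H](COS(=O)(=O)c1ccc(C)cc1)C(O[Si](C)(C)C(C)(C)C)c1ccc(OCC=C)c(OC)c1 | intermediate
16 | THF tBu ester, C7'-OTBS | COc1cc(C(O[Si](C)(C)C(C)(C)C)[C@@H]2CO[C@H](c3ccc(OCC=C)c(OC)c3)[C@H]2C(=O)OC(C)(C)C)ccc1OCC=C | intermediate
17 | THF primary alcohol, C7'-OTBS | COc1cc(C(O[Si](C)(C)C(C)(C)C)[C@@H]2CO[C@H](c3ccc(OCC=C)c(OC)c3)[C@H]2CO)ccc1OCC=C | intermediate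
18 | THF diol (C7' mixture) | COc1cc(C(O)[C@@H]2CO[C@H](c3ccc(OCC=C)c(OC)c3)[C@H]2CO)ccc1OCC=C | intermediate
19 | 4-aroyl-THF ketone | COc1cc(C(=O)[C@@H]2CO[C@H](c3ccc(OCC=C)c(OC)c3)[C@H]2CO)ccc1OCC=C | intermediate
20 | bis-allyl ether of target | COc1cc([C@@H](O)[C@@H]2CO[C@H](c3ccc(OCC=C)c(OC)c3)[C@H]2CO)ccc1OCC=C | intermediate
21 | 7'-hydroxylariciresinol (target) | COc1cc([C@@H](O)[C@@H]2CO[C@H](c3ccc(O)c(OC)c3)[C@H]2CO)ccc1O | target

---

**Total steps:** 16. **Longest linear sequence:** 15 steps (1 → 3 → 7 → 9 → … → 21). Step 2 is a parallel branch.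

**Three steps most likely to fail**
1. **Step 5 (ATH–DKR diastereo- and enantioselectivity with the CH2CO2Me-substituted substrate).**
   - Fallback: change the catalyst class. Run a ketoreductase-catalysed DKR on 9 (KRED panel, pH 7–8), separate any cis-lactone after Step 6, and continue unchanged.
2. **Step 7 (aldol yield, trans selectivity, retro-aldol).**
   - Fallback: replace the aldol with C-acylation of the lactone enolate (2 equiv LiHMDS, aroyl imidazolide) to give the 4-aroyl lactone. Reduce it with a KRED DKR to set C8' and C7' together, then resume at Step 8.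
3. **Step 15 (KRED selectivity on the lipophilic ketone, and β-alkoxy-ketone elimination or C8' epimerisation).**
   - Fallback: reduce 19 with NaBH4 to both C7' epimers and resolve them by lipase (CAL-B, vinyl acetate) kinetic resolution. Recycle the unwanted epimer through Step 14.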